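**Remark on the chemistry.** Daucane numbering is used throughout: C1 is the quaternary ring-fusion carbon (methyl C15), C2 and C3 are CH2, C4 carries OH and isopropyl, C5 is the ring-fusion CH, C6 carries the anisoate, C7 is CH2, C8 carries methyl C14, C8=C9 is the alkene, and C10 carries the acetate. In compounds 11–15 the acyl carbon on C8 is the future C10; C9 is added in step 7. Compound 1 is taken as a catalogue compound.

## Analysis of the target

Compound 26 is a daucane (carotane) sesquiterpenoid diester. A cyclopentane (C1–C5) is cis-fused through the C1–C5 bond to a cycloheptene (C1, C5, C6, C7, C8, C9, C10). It has five contiguous stereocentres, (1S,4R,5R,6S,10S). The C1 methyl, H5, the C4 hydroxyl and the C10 acetate lie on one face (β); the isopropyl group and the C6 anisoate lie on the other. The hardest atom is quaternary C1, wedged between oxygenated C10 and the ring-fusion carbon C5. The second difficulty is that H5 is syn to the tertiary hydroxyl while the isopropyl group sits on the concave face, so a plain isopropyl addition to a cis-fused C4 ketone would give the wrong epimer.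

The seven-membered ring reads C5–C6(O)–C7H2–C8(CH3)=C9–C10(O)–C1. With C6 and C10 at the carbonyl level this is a cyclohepta-1,4-diene (C5=C6, C8=C9) whose only sp3 carbon between the alkenes is C7 and whose ketone C10 abuts quaternary C1. That is the product pattern of a cis-divinylcyclopropane rearrangement in which one 2π partner is a ketene, with C7 as the former cyclopropane CH2.

Sensitive points:
- the C4–OH/C6–O array is an aldol-type unit whenever C6 is a ketone or enol ether (retro-aldol, loss of water to C4=C5);
- the neopentyl allylic acetate at C10 can ionise;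
- two different esters must go on two secondary alcohols beside a free tertiary one.

## Retrosynthetic reasoning

**C6–O and C10–O acyl bonds.** 26 is cut at the anisoate to alcohol 24, which comes from silyl ether 23. The acetate is placed earlier, on 20, when C10–OH is the only secondary hydroxyl. The two secondary alcohols therefore never compete, and the tertiary C4–OH needs no protection.

**C5–H and C6–H.** 23 is traced to the silyl enol ether 22 by removing H2 from C5–C6. The forward step must add both hydrogens from the face of the C4 hydroxyl. A hydroxyl-directed hydrogenation does this and sets the cis ring fusion and the C6 carbinol together. It requires the C6 oxygen to arrive as an enol ether that fluoride can remove later; this is why a silyl group is carried from step 5.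

**C4–isopropyl bond and C10–H.** 22 and 20 lead back through alcohol 18 to the dione 17. With C5 still sp2, 17 is nearly flat and the C1 methyl stands axial on one face. Hydride at C10 and the isopropyl nucleophile at C4 should both enter anti to it, which puts both oxygens syn to the methyl as the target requires. One stereocentre (C1) thus controls C10, C4 and, through C4–OH, C5 and C6.

**C1–C10 bond and the seven-membered ring (key).** 17 is opened by a retro-[3,3] shift to the ketene 16: the C1–C10 bond is cut and the C6–C8 bond is restored as part of a cyclopropane (C6, C7, C8). Ketene 16 comes from diazoketone 15 by Wolff rearrangement. The cut is made here because it removes the ring, the quaternary centre and the C10 carbonyl in one operation. A ketene terminus carries no substituent, so the Cope transition state has only one inside group, the C1 methyl.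

**C9 and the C4 oxygen.** 15 is the oxidation product of 14, which comes from lactone 11 and trimethylsilyldiazomethane 12. The lactone carbonyl becomes C10, the diazo carbon becomes C9, and the lactone oxygen is released as the C4 hydroxyl, which is then oxidised to the ketone that activates C4 for step 11.

**C6–C8 and C7–C8 (cyclopropane).** 11 is cut to the diazo ester 10 by a retro-cyclopropanation. Tying the carbenoid to O4 has two purposes. The lactone can only be cis-fused to the cyclopropane, which gives the cis relation of acyl arm and cyclopentene needed in step 9. The C4 carbinol centre also dictates the cyclopropane configuration, and is erased once it has done so.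

**Building blocks.** 10 comes from 9 by silyl enol ether formation, 9 from the pyruvate 7 via tosylhydrazone 8, and 7 from alcohol 5 and pyruvic acid 6. 5 comes from bromide 2 and stannane 3 via 4, and 2 from enone 1 by enantioselective reduction, the only reagent-controlled stereochemical step.

## Alternatives that were turned down

**Alternative 1:** Ring-closing metathesis at C8=C9 (the textbook route). The forward key step would treat the diene A1, a cyclopentane carrying all five stereocentres and two alkenyl arms, with a ruthenium alkylidene (second-generation Grubbs catalyst). It was turned down because the key step builds only a C=C bond. Every stereocentre must be set beforehand, including C6 and C10 on freely rotating side chains next to a quaternary carbon, where acyclic 1,2-additions give weak control. Closing a trisubstituted alkene in a seven-membered ring beside a neopentyl allylic acetate is also slow. The route would be clearly longer.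

**Alternative 2:** Arene-to-cycloheptatriene ring expansion (intramolecular Buchner reaction). C5 would be inserted as a carbene into the C1–C6 bond of a 2,6-dimethoxy-4-methylphenyl ring, whose O/CH3/O pattern maps onto C6/C8/C10. The diazoketone A2 with Rh2(OAc)4 would give the azulenone A3 in very few steps. It was turned down for three reasons:
- The carbonyl of a diazoketone always ends next to the carbene carbon, here C4 next to C5. The ipso carbon therefore becomes C1 and stays sp2, and the angular methyl must be added later at an enol-ether carbon of a triene that holds a second, equally reactive enol ether.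
- The only stereocentre of A3 (C5–H) is α to the ketone and is lost in the isomerisations needed to tell the two enol ethers apart, so chirality cannot be relayed to C1.
- Putting the methyl on the carbene instead moves the ketone to C2, where the target has no oxygen.

**Alternative 3:** Intermolecular rhodium vinylcarbenoid [4+3] annulation (cyclopropanation then Cope). An untethered analogue of diene 10 would react with a 4-silyloxy vinyldiazoacetate to form the same C7–C8 and C1–C10 bonds under catalyst control, giving the cycloheptadiene ester A4 in one step. It was turned down for two reasons: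
- The carbenoid carbon must carry an acceptor and becomes C8, so A4 has CO2Me where the target has CH3; several redox steps on a hindered dienyl ester would be needed.
- An E enol-ether terminus places the C10 oxygen trans to the C1 methyl (wrong epimer). The Z isomer would put two inside substituents into the boat transition state, which is strongly retarded.

Key step: step 9

## Route

Step 1
Reactants: 1 2-bromo-3-methylcyclopent-2-en-1-one
Product: 2 (1R)-2-bromo-3-methylcyclopent-2-en-1-ol
Conditions: (S)-Me-CBS oxazaborolidine (10 mol %), BH3·SMe2, THF, −20 °C; MeOH quench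
Reagents that add atoms: none
Why: CBS reduction; with the bromoalkene carbon as the large group the (S)-catalyst should deliver hydride to give the 1R alcohol. This centre (C4) is temporary: it sets the cyclopropane in step 6 and is erased in step 8.

Step 2
Reactants: 2 (1R)-2-bromo-3-methylcyclopent-2-en-1-ol; 3 tributyl(1-ethoxyethenyl)stannane
Product: 5 1-[(5R)-5-hydroxy-2-methylcyclopent-1-en-1-yl]ethan-1-one, via enol ether 4 (not isolated)
Conditions: Pd(PPh3)4 (5 mol %), toluene, 100 °C; then 1 M HCl, THF, 0 °C
Reagents that add atoms: tributyl(1-ethoxyethenyl)stannane, CCCC[Sn](CCCC)(CCCC)C(=C)OCC; water, O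
Why: Stille coupling of an alkenyl bromide with the acetyl-anion equivalent, then enol ether hydrolysis; this brings in C6 and C7. The carbinol centre is not enolisable and should survive.

Step 3
Reactants: 5 1-[(5R)-5-hydroxy-2-methylcyclopent-1-en-1-yl]ethan-1-one; 6 2-oxopropanoic acid
Product: 7 (1R)-2-acetyl-3-methylcyclopent-2-en-1-yl 2-oxopropanoate
Conditions: dicyclohexylcarbodiimide, DMAP (cat.), CH2Cl2, 0 °C
Reagents that add atoms: 2-oxopropanoic acid, CC(=O)C(O)=O
Why: Steglich esterification of the secondary allylic alcohol; the pyruvate supplies C8, C14 and the future C10.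

Step 4
Reactants: 7 (1R)-2-acetyl-3-methylcyclopent-2-en-1-yl 2-oxopropanoate
Product: 9 (1R)-2-acetyl-3-methylcyclopent-2-en-1-yl 2-diazopropanoate, via tosylhydrazone 8 (not isolated)
Conditions: TsNHNH2 (1.0 equiv), CH2Cl2, rt; then DBU, 0 °C
Reagents that add atoms: 4-methylbenzenesulfonohydrazide, Cc1ccc(cc1)S(=O)(=O)NN
Why: Condensation at the far more electrophilic α-keto ester carbonyl, then base-induced loss of sulfinate (Bamford–Stevens type) gives the α-diazo ester. The conjugated, hindered methyl ketone should not compete.

Step 5
Reactants: 9 (1R)-2-acetyl-3-methylcyclopent-2-en-1-yl 2-diazopropanoate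
Product: 10 (1R)-3-methyl-2-{1-[(triisopropylsilyl)oxy]ethenyl}cyclopent-2-en-1-yl 2-diazopropanoate
Conditions: i-Pr3SiOTf, Et3N, CH2Cl2, −78 to 0 °C
Reagents that add atoms: triisopropylsilyl trifluoromethanesulfonate, CC(C)[Si](OS(=O)(=O)C(F)(F)F)(C(C)C)C(C)C
Why: Soft enolisation of the methyl ketone at CH3 gives the 2-silyloxy diene. The diazo carbon has no hydrogen and cannot be silylated.

Step 6
Reactants: 10 (1R)-3-methyl-2-{1-[(triisopropylsilyl)oxy]ethenyl}cyclopent-2-en-1-yl 2-diazopropanoate
Product: 11 (4R,6R,8S)-tricyclic lactone: cyclopropane C6–C7–C8 cis-fused to the δ-lactone C8–C10(=O)–O–C4–C5–C6, itself fused at C4–C5 to the 1-methylcyclopentene (C5=C1); OTIPS on C6, CH3 on C8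
Conditions: Rh2(O2CCPh3)4 (1 mol %), CH2Cl2, slow addition, −78 to 0 °C
Reagents that add atoms: none
Why: Intramolecular rhodium-carbenoid cyclopropanation of the electron-rich silyl enol ether by a homoallylic diazo ester; the bulky carboxylate ligands at low temperature suppress 1,2-hydride shift. The six-membered lactone can only be cis-fused to the cyclopropane, so acyl carbon and cyclopentene end on the same face. The carbenoid comes from the O4 face onto the twisted enol ether whose CH2 points to that face and whose OTIPS avoids the C1 methyl, so 4R should give 6R,8S.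

Step 7
Reactants: 11 tricyclic lactone; 12 (diazomethyl)trimethylsilane
Product: 14 2-diazo-1-[(1S,2R)-2-[(5R)-5-hydroxy-2-methylcyclopent-1-en-1-yl]-1-methyl-2-[(triisopropylsilyl)oxy]cyclopropyl]ethan-1-one, via silyl diazoketone 13 (not isolated)
Conditions: 12, n-BuLi, THF, −78 °C; add 11, −78 °C; then MeOH, K2CO3, −20 °C
Reagents that add atoms: trimethylsilyldiazomethane, C[Si](C)(C)C=[N+]=[N-]
Why: Acyl substitution of the lactone by lithiated trimethylsilyldiazomethane (diazoketone synthesis from esters), then C-desilylation; this adds C9 and frees the C4 hydroxyl. A cold quench keeps the alkoxide from attacking the hindered silyl ether.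

Step 8
Reactants: 14 hydroxy diazoketone
Product: 15 2-diazo-1-[(1S,2S)-1-methyl-2-(2-methyl-5-oxocyclopent-1-en-1-yl)-2-[(triisopropylsilyl)oxy]cyclopropyl]ethan-1-one
Conditions: MnO2 (activated, excess), CH2Cl2, rt
Reagents that add atoms: none
Why: Allylic alcohol oxidation; diazoketones tolerate MnO2. It removes the only nucleophile that could trap the ketene and creates the C4 ketone for step 11; the cyclopropane now carries all the chirality.

Step 9
Reactants: 15 diazoketone
Product: 17 (8aS)-6,8a-dimethyl-4-[(triisopropylsilyl)oxy]-2,5-dihydroazulene-3,8(1H,8aH)-dione [(1S)-6-silyloxy-13,12,11-trinordauca-5,8-diene-4,10-dione skeleton], via ketene 16 (not isolated)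
Conditions: AgO2CPh (10 mol %), Et3N, THF, sonication, 45 °C
Reagents that add atoms: none
Why: Silver-promoted Wolff rearrangement (loss of N2, 1,2-shift of cyclopropane carbon C8 onto the diazo carbon) gives ketene 16, whose C9=C10 bond is held cis on the cyclopropane to the enone C5=C1 bond. The two π bonds then undergo a [3,3] sigmatropic (Cope) shift through the endo boat transition state, breaking the strained, donor-weakened C6–C8 bond and forming C1–C10. The closest known reaction type is the tandem Wolff/Cope rearrangement of cis-2-vinylcyclopropyl diazomethyl ketones to fused cycloheptadienones. The seven-membered ring closes by sigmatropic ring expansion of the three-membered ring (3 to 7), not by an end-to-end cyclisation, so the new ring alkenes C5=C6 and C8=C9 are necessarily cis. The only new stereocentre, quaternary C1, is fixed by the cyclopropane configuration through the boat geometry: C10 bonds to the face of C1 that lies over the three-membered ring, with ring carbon C2 outside and the methyl inside, so the (6S,8S)-cyclopropane should give 1S. The step needs the acyl arm and the cyclopentenone to be cis (secured by the cis-fused lactone 11) and the ketene to meet no nucleophile (no hydroxyl after step 8, aprotic medium). It also needs the concerted shift to outrun heterolysis of the donor–acceptor cyclopropane, which would racemise C6 and C8. A ketene terminus has no substituent and is a very reactive 2π partner, which should let the fully substituted, methyl-bearing C1 engage at moderate temperature.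

Step 10
Reactants: 17 bicyclic dione
Product: 18 (8S,8aS)-8-hydroxy-6,8a-dimethyl-4-[(triisopropylsilyl)oxy]-1,2,8,8a-tetrahydroazulen-3(5H)-one [(1S,10S)]
Conditions: NaBH4, CeCl3·7H2O, MeOH, −78 °C
Reagents that add atoms: none
Why: Luche 1,2-reduction of the enone; the vinylogous silyl ester carbonyl at C4 is much less electrophilic. Hydride should enter anti to the axial angular methyl, as in angularly methylated hydrindanones and 17-keto steroids, so the hydroxyl ends syn to the methyl (10S).

Step 11
Reactants: 18 hydroxy enone; 19 isopropylmagnesium chloride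
Product: 20 (1S,4R,10S)-6-[(triisopropylsilyl)oxy]dauca-5,8-diene-4,10-diol
Conditions: 19 (3.5 equiv), CeCl3 (anhydrous), THF, −78 °C; pH 7 buffer quench at −78 °C
Reagents that add atoms: isopropylmagnesium chloride, CC(C)[Mg]Cl
Why: Organocerium 1,2-addition to the vinylogous ester carbonyl; the low basicity of the cerium reagent limits enolisation and β-hydride reduction. Attack anti to the axial C1 methyl, helped by the cerium alkoxide at C10 on the same face, should put isopropyl opposite to the methyl and the hydroxyl syn to it (4R). The neutral cold quench avoids ionisation of the tertiary allylic alcohol and silyl transfer.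

Step 12
Reactants: 20 diol; 21 acetic anhydride
Product: 22 (1S,4R,10S)-4-hydroxy-6-[(triisopropylsilyl)oxy]dauca-5,8-dien-10-yl acetate
Conditions: Ac2O, pyridine, DMAP (cat.), CH2Cl2, 0 °C to rt
Reagents that add atoms: acetic anhydride, CC(=O)OC(C)=O
Why: Acylation of the only secondary alcohol; the hindered tertiary C4 hydroxyl stays free, and basic conditions protect the acid-labile carbinol and enol ether.

Step 13
Reactants: 22 dienyl acetate
Product: 23 (1S,4R,5R,6S,10S)-4-hydroxy-6-[(triisopropylsilyl)oxy]dauc-8-en-10-yl acetate
Conditions: H2 (1 atm), [Ir(cod)(PCy3)(py)]PF6 (5–10 mol %), CH2Cl2, 0 °C to rt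
Reagents that add atoms: none
Why: Hydroxyl-directed homogeneous hydrogenation: the cationic iridium centre binds the tertiary allylic C4 hydroxyl and delivers both hydrogens to the same face of the tetrasubstituted C5=C6 enol ether. This sets H5 syn to the hydroxyl (cis ring fusion, 5R) and the C6 oxygen on the opposite face (6S). The acetate is a poor ligand, so the trisubstituted C8=C9 alkene is not activated.

Step 14
Reactants: 23 silyl ether
Product: 24 (1S,4R,5R,6S,10S)-4,6-dihydroxydauc-8-en-10-yl acetate
Conditions: TBAF, AcOH (1:1), THF, 0 °C
Reagents that add atoms: none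
Why: Fluoride cleavage of the secondary silyl ether; buffering with acetic acid prevents acetate cleavage or migration.

Step 15
Reactants: 24 diol monoacetate; 25 4-methoxybenzoyl chloride
Product: 26 (1S,4R,5R,6S,10S)-10-acetoxy-4-hydroxydauc-8-en-6-yl 4-methoxybenzoate (target)
Conditions: 25, DMAP, pyridine, CH2Cl2, rt
Reagents that add atoms: 4-methoxybenzoyl chloride, COc1ccc(cc1)C(Cl)=O
Why: DMAP-catalysed acylation of the secondary C6 alcohol; the tertiary C4 hydroxyl should not react under these conditions.

## Compound list

1 | 2-bromo-3-methylcyclopent-2-en-1-one | CC1=C(Br)C(=O)CC1 | starting material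
2 | (1R)-2-bromo-3-methylcyclopent-2-en-1-ol | O[C@@H]1CCC(C)=C1Br | intermediate
3 | tributyl(1-ethoxyethenyl)stannane | CCCC[Sn](CCCC)(CCCC)C(=C)OCC | starting material
4 | (1R)-2-(1-ethoxyethenyl)-3-methylcyclopent-2-en-1-ol (enol ether) | CCOC(=C)C1=C(C)CC[C@H]1O | intermediate (not isolated)
5 | 1-[(5R)-5-hydroxy-2-methylcyclopent-1-en-1-yl]ethan-1-one | CC(=O)C1=C(C)CC[C@H]1O | intermediate
6 | 2-oxopropanoic acid (pyruvic acid) | CC(=O)C(O)=O | starting material
7 | (1R)-2-acetyl-3-methylcyclopent-2-en-1-yl 2-oxopropanoate | CC(=O)C1=C(C)CC[C@H]1OC(=O)C(C)=O | intermediate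
8 | (1R)-2-acetyl-3-methylcyclopent-2-en-1-yl 2-[2-(4-methylbenzenesulfonyl)hydrazinylidene]propanoate (tosylhydrazone) | CC(=O)C1=C(C)CC[C@H]1OC(=O)C(C)=NNS(=O)(=O)c1ccc(C)cc1 | intermediate (not isolated)
9 | (1R)-2-acetyl-3-methylcyclopent-2-en-1-yl 2-diazopropanoate | CC(=O)C1=C(C)CC[C@H]1OC(=O)C(C)=[N+]=[N-] | intermediate
10 | (1R)-3-methyl-2-{1-[(triisopropylsilyl)oxy]ethenyl}cyclopent-2-en-1-yl 2-diazopropanoate | C=C(O[Si](C(C)C)(C(C)C)C(C)C)C1=C(C)CC[C@H]1OC(=O)C(C)=[N+]=[N-] | intermediate
11 | (4R,6R,8S)-tricyclic lactone (cyclopropane C6–C7–C8 cis-fused to δ-lactone C8–C10(=O)–O–C4–C5–C6, fused at C4–C5 to 1-methylcyclopentene; 6-OTIPS, 8-CH3) | CC(C)[Si](C(C)C)(C(C)C)O[C@@]12C[C@]1(C)C(=O)O[C@@H]1CCC(C)=C21 | intermediate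
12 | (diazomethyl)trimethylsilane | C[Si](C)(C)C=[N+]=[N-] | starting material
13 | 2-diazo-2-(trimethylsilyl) analogue of 14 (silyl diazoketone) | CC(C)[Si](C(C)C)(C(C)C)O[C@@]1(C2=C(C)CC[C@H]2O)C[C@]1(C)C(=O)C(=[N+]=[N-])[Si](C)(C)C | intermediate (not isolated)
14 | 2-diazo-1-[(1S,2R)-2-[(5R)-5-hydroxy-2-methylcyclopent-1-en-1-yl]-1-methyl-2-[(triisopropylsilyl)oxy]cyclopropyl]ethan-1-one | CC(C)[Si](C(C)C)(C(C)C)O[C@@]1(C2=C(C)CC[C@H]2O)C[C@]1(C)C(=O)C=[N+]=[N-] | intermediate
15 | 2-diazo-1-[(1S,2S)-1-methyl-2-(2-methyl-5-oxocyclopent-1-en-1-yl)-2-[(triisopropylsilyl)oxy]cyclopropyl]ethan-1-one | CC(C)[Si](C(C)C)(C(C)C)O[C@@]1(C2=C(C)CCC2=O)C[C@]1(C)C(=O)C=[N+]=[N-] | intermediate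
16 | ketene from 15 (C8–CH=C=O, same cyclopropane configuration) | CC(C)[Si](C(C)C)(C(C)C)O[C@@]1(C2=C(C)CCC2=O)C[C@]1(C)C=C=O | intermediate (not isolated)
17 | (8aS)-6,8a-dimethyl-4-[(triisopropylsilyl)oxy]-2,5-dihydroazulene-3,8(1H,8aH)-dione | O=C1CC[C@]2(C)C(=O)C=C(C)CC(O[Si](C(C)C)(C(C)C)C(C)C)=C12 | intermediate
18 | (8S,8aS)-8-hydroxy-6,8a-dimethyl-4-[(triisopropylsilyl)oxy]-1,2,8,8a-tetrahydroazulen-3(5H)-one | O=C1CC[C@]2(C)[C@@H](O)C=C(C)CC(O[Si](C(C)C)(C(C)C)C(C)C)=C12 | intermediate
19 | isopropylmagnesium chloride | CC(C)[Mg]Cl | starting material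
20 | (1S,4R,10S)-6-[(triisopropylsilyl)oxy]dauca-5,8-diene-4,10-diol | CC(C)[C@]1(O)CC[C@]2(C)[C@@H](O)C=C(C)CC(O[Si](C(C)C)(C(C)C)C(C)C)=C12 | intermediate
21 | acetic anhydride | CC(=O)OC(C)=O | starting material
22 | (1S,4R,10S)-4-hydroxy-6-[(triisopropylsilyl)oxy]dauca-5,8-dien-10-yl acetate | CC(C)[C@]1(O)CC[C@]2(C)[C@@H](OC(C)=O)C=C(C)CC(O[Si](C(C)C)(C(C)C)C(C)C)=C12 | intermediate
23 | (1S,4R,5R,6S,10S)-4-hydroxy-6-[(triisopropylsilyl)oxy]dauc-8-en-10-yl acetate | CC(C)[C@]1(O)CC[C@]2(C)[C@@H](OC(C)=O)C=C(C)C[C@H](O[Si](C(C)C)(C(C)C)C(C)C)[C@H]12 | intermediate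
24 | (1S,4R,5R,6S,10S)-4,6-dihydroxydauc-8-en-10-yl acetate | CC(C)[C@]1(O)CC[C@]2(C)[C@@H](OC(C)=O)C=C(C)C[C@H](O)[C@H]12 | intermediate
25 | 4-methoxybenzoyl chloride | COc1ccc(cc1)C(Cl)=O | starting material
26 | (1S,4R,5R,6S,10S)-10-acetoxy-4-hydroxydauc-8-en-6-yl 4-methoxybenzoate | COc1ccc(C(=O)O[C@H]2CC(C)=C[C@H](OC(C)=O)[C@@]3(C)CC[C@@](O)(C(C)C)[C@@H]23)cc1 | target

## Step count and least certain steps

Total step count: 15. Longest linear sequence: 15 (1 to 26).

**Step 9 (key step).** Three processes could compete with the concerted shift. The donor–acceptor cyclopropane could open heterolytically, which would scramble C6 and C8 and so the configuration at C1. The ketene could be consumed by dimerisation or by the amine. The shift itself could be slow because the methyl at the fully substituted terminus C1 points into the boat.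
Fallback: from 11, reduction with i-Bu2AlH at −78 °C should give the lactol F1. Wittig reaction with the ylide from (4-methoxybenzyloxymethyl)triphenylphosphonium chloride should give the enol ether F2 with the C4 hydroxyl free, and MnO2 the enone F3. Heating in toluene (80–110 °C) should then effect the classical cis-divinylcyclopropane rearrangement to the benzyl-type ether F4 (an E substituent ends trans to the C1 methyl). DDQ should free the allylic alcohol F5, and MnO2 should oxidise it to 17, where the route is rejoined; the C10 configuration is irrelevant because it is erased.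

**Step 6.** 1,2-Hydride migration in the methyl-substituted carbenoid could outrun cyclopropanation, and facial control by the C4 centre could be incomplete. The diastereomers of 11 are separable, so the enantiomeric purity of 17 can still be secured at this stage.
Fallback: from 5, acylation with 2,5-dioxopyrrolidin-1-yl diazoacetate should give the diazoacetate F6 and silylation as in step 5 the dienol ether F7. Rh2(OAc)4 should give the nor-methyl lactone F8, since this carbenoid has no β-hydrogen. Deprotonation with LiN(i-Pr)2 and methylation with MeI at C8 should give 11; methyl can only enter with retention because C8 is a fusion atom of the cis-fused lactone.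

**Step 11.** The hindered secondary nucleophile may enolise or reduce the ketone, and facial discrimination by a methyl group two bonds away may be incomplete.
Fallback: from 18, 2-propenylmagnesium bromide with CeCl3 (sp2, smaller, no β-hydride) should give the isopropenyl carbinol F9. H2 with RhCl(PPh3)3 should saturate only the 1,1-disubstituted alkene to give 20.

**Step 13.** Over-reduction of the C8=C9 alkene is possible, as is acid-promoted loss of the tertiary allylic hydroxyl under the cationic catalyst. The angular methyl on the same face may also slow the directed delivery.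

## Further compounds

F1 | step 9 | lactol from 11 (C8–CH(OH)–O–C4, anomer mixture) | CC(C)[Si](C(C)C)(C(C)C)O[C@@]12C[C@]1(C)C(O)O[C@@H]1CCC(C)=C21
F2 | step 9 | (E)-2-(4-methoxybenzyloxy)ethenyl cyclopropane with free C4 hydroxyl (Z isomer converges) | CC(C)[Si](C(C)C)(C(C)C)O[C@@]1(C2=C(C)CC[C@H]2O)C[C@]1(C)/C=C/OCc1ccc(OC)cc1
F3 | step 9 | C4 ketone of F2 | CC(C)[Si](C(C)C)(C(C)C)O[C@@]1(C2=C(C)CCC2=O)C[C@]1(C)/C=C/OCc1ccc(OC)cc1
F4 | step 9 | (8R,8aS)-8-(4-methoxybenzyloxy)-6,8a-dimethyl-4-[(triisopropylsilyl)oxy]-1,2,8,8a-tetrahydroazulen-3(5H)-one | O=C1CC[C@]2(C)[C@H](OCc3ccc(OC)cc3)C=C(C)CC(O[Si](C(C)C)(C(C)C)C(C)C)=C12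
F5 | step 9 | (8R,8aS)-8-hydroxy-6,8a-dimethyl-4-[(triisopropylsilyl)oxy]-1,2,8,8a-tetrahydroazulen-3(5H)-one (10-epimer of 18) | O=C1CC[C@]2(C)[C@H](O)C=C(C)CC(O[Si](C(C)C)(C(C)C)C(C)C)=C12
F6 | step 6 | (1R)-2-acetyl-3-methylcyclopent-2-en-1-yl 2-diazoacetate | CC(=O)C1=C(C)CC[C@H]1OC(=O)C=[N+]=[N-]
F7 | step 6 | (1R)-3-methyl-2-{1-[(triisopropylsilyl)oxy]ethenyl}cyclopent-2-en-1-yl 2-diazoacetate | C=C(O[Si](C(C)C)(C(C)C)C(C)C)C1=C(C)CC[C@H]1OC(=O)C=[N+]=[N-]
F8 | step 6 | 8-demethyl analogue of lactone 11 | CC(C)[Si](C(C)C)(C(C)C)O[C@@]12C[C@@H]1C(=O)O[C@@H]1CCC(C)=C21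
F9 | step 11 | (1S,4R,10S)-4-(prop-1-en-2-yl) analogue of 20 | CC(=C)[C@]1(O)CC[C@]2(C)[C@@H](O)C=C(C)CC(O[Si](C(C)C)(C(C)C)C(C)C)=C12
A1 | alternative 1 | 8,9-seco diene of 26 (C7–C8(CH3)=CH2 and C10–CH=CH2 arms on the fully substituted cyclopentane) | COc1ccc(cc1)C(=O)O[C@@H](CC(C)=C)[C@@H]1[C@](O)(C(C)C)CC[C@]1(C)[C@@H](OC(C)=O)C=C
A2 | alternative 2 | 1-diazo-4-(2,6-dimethoxy-4-methylphenyl)butan-2-one | COc1cc(C)cc(OC)c1CCC(=O)C=[N+]=[N-]
A3 | alternative 2 | (8aS)-4,8-dimethoxy-6-methyl-3,8a-dihydroazulen-1(2H)-one | O=C1CCC2=C(OC)C=C(C)C=C(OC)[C@@H]12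
A4 | alternative 3 | methyl (4R,3aS)-4,8-bis[(tert-butyldimethylsilyl)oxy]-3a-methyl-1-oxo-1,2,3,3a,4,7-hexahydroazulene-6-carboxylate (17 with CO2CH3 at C8 and a 10R silyloxy group) | O=C1CC[C@]2(C)[C@H](O[Si](C)(C)C(C)(C)C)C=C(C(=O)OC)CC(O[Si](C)(C)C(C)(C)C)=C12
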